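At 6.0 d I had to say how much electrophile had reacted and how much unused nucleophile was still free. I counted turnovers.

| setting | delta | eta | theta | flask |
|---|---|---|---|---|
| electrophile | 0.050 M (fed, over 6.0 h) | 0.050 M (fed, over 6.0 h) | 0.075 M (fed, over 6.0 h) | 0.050 M (fed, over 6.0 h) |
| nucleophile | 2.8 equiv | 4.4 equiv | 2 equiv | 2.00 equiv |
| remark | run made earlier; the fed solution adds 0.20 times the starting volume | run made earlier; the fed solution adds 0.20 times the starting volume | run made earlier; the fed solution adds 0.20 times the starting volume | the fed solution adds 0.20 times the starting volume |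
| time |  |  |  | 6.0 d |

- delta (time / d: electrophile / %, target / %): 0.250: 73.4, 26.8; 0.625: 37.2, 61.6; 1.25: 16.6, 82.1; 2.08: 7.1, 91.3; 3.00: 3.8, 94.0; 4.00: 2.0, 94.1
- eta (time / d: electrophile / %, target / %): 0.625: 19.9, 79.2; 1.25: 4.3, 92.6; 1.67: 0.7, 94.9; 2.50: 0.6, 92.2; 3.00: 0, 91.2; 4.00: 0, 88.5
- theta (time / d: electrophile / %, target / %): 0.625: 40.6, 59.1; 1.25: 22.9, 75.5; 2.00: 16.1, 83.4; 3.00: 10.3, 87.2; 4.00: 8.2, 89.0

(readings scatter by 0.5 percentage points)

- amounts are per litre of the starting volume; all of the dose is in the solution fed
- the earlier runs do not show how much of nucleophile is bound; that part of a forecast is a guess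

1. part of the electrophile that has reacted at 6.0 d
2. share of the unused nucleophile that is free and not bound as protonated nucleophile, at 6.0 d

1. Nucleophile. By hand, at 2.00 equiv one nucleophile per electrophile forms target and one ends as protonated nucleophile. Free nucleophile then falls in step with electrophile, and the reciprocal of the fraction left rises evenly. By hand, nucleophile above 2.00 equiv should shorten the tail, with the charge held. At 4.00 d the delta run, with 2.8 equiv, held 2.0% electrophile, less than the 8.2% of the theta run, though theta had the larger charge.

2. Electrophile. By hand, that rise goes with the charge, at fixed equivalents. The theta readings rose 2.85 /d, so I scaled the flask to 1.90 /d.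

3. Feed. By hand, a steady feed counts as a charge at its middle, and 6.0 h is far shorter than 6.0 d. The clock ran 5.88 d.

4. Time. I got 11.1. This is the turnover count, the rise per day times the counted time, a Damköhler number. At 2.00 equiv the fraction left is one over one plus the count. That gave 8.23% left and 91.8% reacted.

5. Binding. The runs do not show it. Assuming complete binding, I got a free share of 15.2%, a guess.

The forecast gave 91.5% and 15%, where I had 91.8% and 15.2%. Of its share it said: “This figure is largely assumed.”

The flask gave 91.7% and 13.9%.

    electrophile + nucleophile → acid set free + target (k = 0.0164 /M/min)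
    nucleophile + acid set free ⇌ protonated nucleophile, settled at all times (K = 54000 /M)
    nucleophile + target → over-reaction product A (k = 2.18 × 10⁻⁴ /M/min)
    target → over-reaction product B (k = 9.26 × 10⁻⁷ /min)

At 6.00 d the flask's step to target used nucleophile 7.0 times as fast as the step to over-reaction product A. At 0.555 d the half-life of nucleophile by that side step was 120 d, longer than 6.0 d. In the neighbour flask with 0.085 M electrophile, equivalents held, the count scaled to 19.0, leaving 5.00%. It computed to 5.34% left and 94.7% reacted.

The data come from a simulation with constants of no real substance; scatter was added.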